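**Retrosynthetic overview**
- The methylene bridge is cut at its bond to ring B (C6 of the cyclohexadienone). The bridge carbon then becomes the formyl carbon of a 2H-chromene-6-carbaldehyde, and the two halves are joined last by a reductive Knoevenagel alkylation.
- Ring A rests on one feature: in 2H-chromene numbering the pyran oxygen O1 (on C8a) is para to the bridge-bearing C6, and the isobutyryl carbon C8 lies between O1 and the 7-OH. The C8 acyl group is therefore removed first. The pyran ring is then opened at C4–C4a to the para-O-(1,1-dimethylpropargyl) ether of mirror-symmetric 2,4,6-trihydroxybenzaldehyde (gold hydroarylation).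
- Ring B: the quaternary C4 (methyl, prenyl, S) is cut at the prenyl bond. This gives 2,4,6-trihydroxy-3-methylisobutyrophenone (from 2,4,6-trihydroxytoluene) for an enantioselective dearomative prenylation.
- Ring order: both benzene rings are bought; the pyran ring is closed in step 2, ring B is dearomatised in step 6, and the halves are joined in step 7.

Key step: step 2

Remark: ring B is drawn and named in the enol tautomer of the given SMILES, to which the descriptor 4S refers; the sense of induction of the chiral ligand in step 6 cannot be predicted with certainty and is to be fixed by a pilot run (the ligand antipode is used if required).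

**Step 1**
Reactants: 1 2,4,6-trihydroxybenzaldehyde; 2 2-methylbut-3-yn-2-ol
Product: 4 2,6-dihydroxy-4-[(2-methylbut-3-yn-2-yl)oxy]benzaldehyde, via 2-methylbut-3-yn-2-yl trifluoroacetate 3 (not isolated)
Conditions: 2 (1.1 equiv), (CF3CO)2O, DBU, MeCN, −5 °C; then 1, DBU (1.1 equiv), CuCl2·2H2O (1 mol%), MeCN, −5 → 0 °C
Reagents that add atoms: none
Why: Copper-catalysed propargylic etherification of a phenoxide with a tertiary propargylic trifluoroacetate should alkylate the 4-OH, because this hydroxyl is para to the formyl group, hence the most acidic and the only one outside the formyl chelate, and the mirror plane of 1 through this oxygen allows only one such ether.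

**Step 2**
Reactants: 4 2,6-dihydroxy-4-[(2-methylbut-3-yn-2-yl)oxy]benzaldehyde
Product: 5 5,7-dihydroxy-2,2-dimethyl-2H-chromene-6-carbaldehyde
Conditions: Ph3PAuNTf2 (3 mol%), CH2Cl2, rt
Reagents that add atoms: none
Why: Cationic monovalent gold binds the terminal alkyne of 4 as a π-complex, the arene carbon ortho to the ether oxygen (activated ortho/para by three oxygen donors and only meta to the formyl group) attacks the terminal alkyne carbon anti to gold, and rearomatisation followed by protodeauration of the vinylgold species releases 5 and the catalyst. The closest known reaction type is the gold-catalysed intramolecular hydroarylation (alkyne Friedel–Crafts alkenylation) that turns aryl 1,1-dimethylpropargyl ethers into 2,2-dimethyl-2H-chromenes. The pyran ring is closed in the 6-endo-dig mode with formation of the C4–C4a bond, the gem-dimethyl group and the strain of a 3-methylene-2,3-dihydrobenzofuran disfavouring the 5-exo-dig attack at the internal alkyne carbon. No stereocentre is formed. The selectivity needed is regiochemical (pyran oxygen para to the formyl carbon, with C8 left free); it is secured because the O–CMe2 bond made in step 1 is kept and the two ortho carbons of 4 are related by the mirror plane through C1 and C4, so either closure gives the same chromene. A competing gold-promoted propargyl Claisen pathway would converge on the same product for the same reason.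

**Step 3**
Reactants: 5 5,7-dihydroxy-2,2-dimethyl-2H-chromene-6-carbaldehyde; 6 isobutyryl chloride (2-methylpropanoyl chloride)
Product: 7 5,7-dihydroxy-2,2-dimethyl-8-(2-methylpropanoyl)-2H-chromene-6-carbaldehyde
Conditions: 6 (1.2 equiv), TiCl4 (2.5 equiv), CH2Cl2, −20 → 0 °C; ice-water
Reagents that add atoms: none
Why: Friedel–Crafts (Fries-type, titanium phenolate-directed) C-acylation can only take place at C8, the single unsubstituted ring carbon (ortho to O7 and O1, para to O5), and the cold, short exposure is chosen because the chromene alkene, whose donor oxygens are conjugated with the 6-formyl group, is expected to tolerate the Lewis acid at low temperature.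

**Step 4**
Reactants: 8 2,4,6-trihydroxytoluene; 6 isobutyryl chloride
Product: 9 1-(2,4,6-trihydroxy-3-methylphenyl)-2-methylpropan-1-one
Conditions: AlCl3 (3.5 equiv), PhNO2/CH2Cl2, 0 °C → rt; ice/1 M HCl
Reagents that add atoms: none
Why: Friedel–Crafts acylation of a phloroglucinol nucleus should give one product, since the two free ring carbons of 8 are equivalent and the first acyl group deactivates the ring towards a second acylation.

**Step 5**
Reactants: 10 3-methylbut-2-en-1-ol
Product: 11 methyl 3-methylbut-2-en-1-yl carbonate
Conditions: ClCO2Me, pyridine, CH2Cl2, 0 °C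
Reagents that add atoms: methyl chloroformate, COC(Cl)=O
Why: Alkoxycarbonylation of a primary allylic alcohol with a chloroformate and pyridine as acid scavenger is routine and gives the ionisable carbonate needed for π-allyl formation.

**Step 6**
Reactants: 9 1-(2,4,6-trihydroxy-3-methylphenyl)-2-methylpropan-1-one; 11 methyl 3-methylbut-2-en-1-yl carbonate
Product: 12 (4S)-3,5-dihydroxy-4-methyl-4-(3-methylbut-2-en-1-yl)-2-(2-methylpropanoyl)cyclohexa-2,5-dien-1-one
Conditions: Pd2(dba)3·CHCl3 (2.5 mol%), (1R,2R)-N,N'-bis[2-(diphenylphosphanyl)benzoyl]cyclohexane-1,2-diamine (7.5 mol%), CH2Cl2, 0 °C → rt; 11 limiting (0.95 equiv)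
Reagents that add atoms: none
Why: Proposed new method: zerovalent palladium ionises 11 to a 1,1-dimethyl-π-allyl complex with loss of CO2 and methoxide, which deprotonates 9; the phloroglucinolate should attack the unsubstituted allyl terminus through its methyl-bearing ring carbon (the site preferred in base-mediated gem-dialkylation of acylphloroglucinols, while O-allylation is reversible under palladium), and the chiral pocket of the diphosphine differentiates the two enantiotopic faces of the planar nucleophile to set the quaternary 4S centre; the closest known reaction types are the racemic base-mediated dearomative prenylation of alkylated acylphloroglucinols and the palladium-catalysed asymmetric allylic dearomatisation of naphthols and phenols (Tsuji–Trost allylic alkylation).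

**Step 7**
Reactants: 7 5,7-dihydroxy-2,2-dimethyl-8-(2-methylpropanoyl)-2H-chromene-6-carbaldehyde; 12 (4S)-3,5-dihydroxy-4-methyl-4-(3-methylbut-2-en-1-yl)-2-(2-methylpropanoyl)cyclohexa-2,5-dien-1-one
Product: 14 (4S)-6-{[5,7-dihydroxy-2,2-dimethyl-8-(2-methylpropanoyl)-2H-chromen-6-yl]methyl}-3,5-dihydroxy-4-methyl-4-(3-methylbut-2-en-1-yl)-2-(2-methylpropanoyl)cyclohexa-2,5-dien-1-one (target), via Knoevenagel alkylidene 13 (not isolated)
Conditions: diethyl 2,6-dimethyl-1,4-dihydropyridine-3,5-dicarboxylate (Hantzsch ester, 1.2 equiv), L-proline (20 mol%), CH2Cl2, rt, dark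
Reagents that add atoms: none
Why: Amine-catalysed Knoevenagel condensation of the aldehyde with the only acidic C–H of 12 (C6, between the C1 carbonyl and the C5 enol) should give the electron-poor alkylidene 13, which the dihydropyridine reduces by conjugate hydride transfer (three-component reductive alkylation of cyclic 1,3-diones), while the prenyl and chromene alkenes are not hydride acceptors and the quaternary C4 centre, lacking an α-hydrogen, is untouched at room temperature.

**Compound list**
1 | 2,4,6-trihydroxybenzaldehyde | O=Cc1c(O)cc(O)cc1O | starting material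
2 | 2-methylbut-3-yn-2-ol | CC(C)(O)C#C | starting material
3 | 2-methylbut-3-yn-2-yl trifluoroacetate | CC(C)(OC(=O)C(F)(F)F)C#C | intermediate
4 | 2,6-dihydroxy-4-[(2-methylbut-3-yn-2-yl)oxy]benzaldehyde | O=Cc1c(O)cc(OC(C)(C)C#C)cc1O | intermediate
5 | 5,7-dihydroxy-2,2-dimethyl-2H-chromene-6-carbaldehyde | O=Cc1c(O)cc2OC(C)(C)C=Cc2c1O | intermediate
6 | isobutyryl chloride (2-methylpropanoyl chloride) | CC(C)C(Cl)=O | starting material
7 | 5,7-dihydroxy-2,2-dimethyl-8-(2-methylpropanoyl)-2H-chromene-6-carbaldehyde | O=Cc1c(O)c(C(=O)C(C)C)c2OC(C)(C)C=Cc2c1O | intermediate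
8 | 2,4,6-trihydroxytoluene (2-methylbenzene-1,3,5-triol) | Cc1c(O)cc(O)cc1O | starting material
9 | 1-(2,4,6-trihydroxy-3-methylphenyl)-2-methylpropan-1-one | CC(C)C(=O)c1c(O)cc(O)c(C)c1O | intermediate
10 | 3-methylbut-2-en-1-ol | CC(C)=CCO | starting material
11 | methyl 3-methylbut-2-en-1-yl carbonate | COC(=O)OCC=C(C)C | intermediate
12 | (4S)-3,5-dihydroxy-4-methyl-4-(3-methylbut-2-en-1-yl)-2-(2-methylpropanoyl)cyclohexa-2,5-dien-1-one | CC(C)=CC[C@@]1(C)C(O)=CC(=O)C(C(=O)C(C)C)=C1O | intermediate
13 | (4R)-6-{[5,7-dihydroxy-2,2-dimethyl-8-(2-methylpropanoyl)-2H-chromen-6-yl]methylidene}-3-hydroxy-4-methyl-4-(3-methylbut-2-en-1-yl)-2-(2-methylpropanoyl)cyclohex-2-ene-1,5-dione (alkene geometry undefined; same spatial arrangement at C4 as in 12, the descriptor changes with the tautomer) | CC(C)=CC[C@@]1(C)C(=O)C(=Cc2c(O)c3C=CC(C)(C)Oc3c(C(=O)C(C)C)c2O)C(=O)C(C(=O)C(C)C)=C1O | intermediate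
14 | (4S)-6-{[5,7-dihydroxy-2,2-dimethyl-8-(2-methylpropanoyl)-2H-chromen-6-yl]methyl}-3,5-dihydroxy-4-methyl-4-(3-methylbut-2-en-1-yl)-2-(2-methylpropanoyl)cyclohexa-2,5-dien-1-one | CC(C)=CC[C@@]1(C)C(O)=C(Cc2c(O)c3c(c(C(=O)C(C)C)c2O)OC(C)(C)C=C3)C(=O)C(C(=O)C(C)C)=C1O | target

**Step count**
Total: 7 steps. Longest linear sequence: 4 steps (1, 2, 3, 7).

**Steps most likely to fail**

Step 6. The risks are competing prenylation at the unsubstituted ring carbon followed by rearomatisation, a second prenylation at C6 of the product, and weak enantiofacial discrimination. The fallback sets out from 9 and uses known chemistry. The methyl-bearing carbon is prenylated without asymmetric induction (3-methylbut-2-enyl bromide, NaOMe, MeOH, 0 °C; the classical base-mediated dearomative C-alkylation) to give racemic 3,5-dihydroxy-4-methyl-4-(3-methylbut-2-en-1-yl)-2-(2-methylpropanoyl)cyclohexa-2,5-dien-1-one F1. Preparative chromatography on a chiral stationary phase (amylose tris(3,5-dimethylphenylcarbamate), supercritical CO2/MeOH with formic acid) then separates the enantiomers. The 4S enantiomer is 12, where the route is rejoined; (4R)-3,5-dihydroxy-4-methyl-4-(3-methylbut-2-en-1-yl)-2-(2-methylpropanoyl)cyclohexa-2,5-dien-1-one F2 is set aside. The configuration is assigned by electronic circular dichroism against calculation.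

Step 7. The risks are sluggish condensation of the doubly hydrogen-bonded, electron-rich aldehyde, addition of a second molecule of 12 to the alkylidene before hydride transfer, and cyclodehydration towards a xanthene. The fallback sets out from 7 and separates bridge activation from C–C bond formation. Reductive amination (Me2NH, NaBH(OAc)3, 1,2-dichloroethane, rt) gives the phenolic Mannich base 1-{6-[(dimethylamino)methyl]-5,7-dihydroxy-2,2-dimethyl-2H-chromen-8-yl}-2-methylpropan-1-one F3. Warming F3 with 12 in toluene at 50 °C expels dimethylamine to form the ortho-quinone methide 5-hydroxy-2,2-dimethyl-6-methylidene-8-(2-methylpropanoyl)-2H-chromen-7(6H)-one F4. This is trapped by conjugate addition of the enol carbon C6 of 12, rejoining the route at 14.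

Step 3. The risks are acid-induced oligomerisation through protonation of the chromene alkene and incomplete acylation of the formyl-deactivated ring. The fallback sets out from 5 and replaces electrophilic substitution under Lewis acid by chelation-directed acylation of a phenolate. Mg(OMe)2 (1 equiv, MeOH, then solvent exchange to toluene) gives magnesium 6-formyl-2,2-dimethyl-2H-chromene-5,7-diolate F5. Treatment with 6 in toluene (0 °C → rt, dilute HCl work-up) should deliver the acyl group to the ortho carbon C8 through the magnesium chelate (ortho-acylation of magnesium phenolates), rejoining the route at 7.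

**Further compounds**
F1 | step 6 | racemic 3,5-dihydroxy-4-methyl-4-(3-methylbut-2-en-1-yl)-2-(2-methylpropanoyl)cyclohexa-2,5-dien-1-one | CC(C)=CCC1(C)C(O)=CC(=O)C(C(=O)C(C)C)=C1O
F2 | step 6 | (4R)-3,5-dihydroxy-4-methyl-4-(3-methylbut-2-en-1-yl)-2-(2-methylpropanoyl)cyclohexa-2,5-dien-1-one | CC(C)=CC[C@]1(C)C(O)=CC(=O)C(C(=O)C(C)C)=C1O
F3 | step 7 | 1-{6-[(dimethylamino)methyl]-5,7-dihydroxy-2,2-dimethyl-2H-chromen-8-yl}-2-methylpropan-1-one | CN(C)Cc1c(O)c(C(=O)C(C)C)c2OC(C)(C)C=Cc2c1O
F4 | step 7 | 5-hydroxy-2,2-dimethyl-6-methylidene-8-(2-methylpropanoyl)-2H-chromen-7(6H)-one | C=C1C(=O)C(C(=O)C(C)C)=C2OC(C)(C)C=CC2=C1O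
F5 | step 3 | magnesium 6-formyl-2,2-dimethyl-2H-chromene-5,7-diolate | O=Cc1c([O-])cc2OC(C)(C)C=Cc2c1[O-].[Mg+2]
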